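**Retrosynthetic overview** (azulene numbering of the target)
1. C4–O: the ester goes on last, by selective acylation of the secondary alcohol of a diol enone with 3,4,5-trimethoxybenzoyl chloride.
2. Seven-membered ring, C6=C7: ring-closing metathesis of a cyclopentane carrying an acryloyl group on C8a and a methallyl carbinol on C3a.
3. Key bond C8–C8a: the acryloyl group comes from a tertiary cyclopentyl pinacol boronate (boron on the former enone β-carbon, a homoenolate equivalent) and lithiated methoxyallene (an acryloyl anion equivalent), by a stereoretentive 1,2-boronate shift and oxidation.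
4. C3 carbinol from the cyclopentanone and iPrMgCl; C8a–B, C3a and C4 are set together from 3-methylcyclopent-2-en-1-one, B2pin2 and 3-methylbut-3-enal by asymmetric conjugate borylation with aldol trapping.
5. Ring order: the five-membered ring is bought as 3-methylcyclopent-2-en-1-one; the seven-membered ring is closed in the second-last step.

Assumption: (R,R)-QuinoxP* is taken as the ligand enantiomer that gives the (3R) boronate; if the sense of induction is the opposite, (S,S)-QuinoxP* is used.

**Route**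

Step 1
Reactants: 1 3-methylbut-3-en-1-ol
Product: 2 3-methylbut-3-enal
Conditions: Dess–Martin periodinane (1.1 equiv), NaHCO3 (3 equiv), CH2Cl2, 0 °C to rt; filtered, used at once as a cold CH2Cl2 solution
Reagents that add atoms: none
Why: Dess–Martin oxidation of a primary alcohol stops at the aldehyde, and the bicarbonate buffer keeps the β,γ-unsaturated aldehyde from isomerising to the conjugated enal; no stereocentre is formed.

Step 2
Reactants: 3 3-methylcyclopent-2-en-1-one; 2 3-methylbut-3-enal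
Product: 5 (2S,3R)-2-[(1S)-1-hydroxy-3-methylbut-3-en-1-yl]-3-methyl-3-(4,4,5,5-tetramethyl-1,3,2-dioxaborolan-2-yl)cyclopentan-1-one, via boron enolate 4 (not isolated)
Conditions: Cu(MeCN)4PF6 (10 mol %), (R,R)-QuinoxP* (12 mol %), LiOtBu (15 mol %), B2pin2 (1.05 equiv), THF/DMSO 9:1, rt; then 2 (1.5 equiv), −30 °C; pH 7 buffer
Reagents that add atoms: bis(pinacolato)diboron, CC1(C)OB(OC1(C)C)B1OC(C)(C)C(C)(C)O1
Why: Enantioselective copper-catalysed conjugate borylation (a monovalent copper boryl under QuinoxP* control) sets the boron-bearing quaternary carbon (3R) and gives the pinacolboron (E)-enolate 4 regiospecifically, which adds to aldehyde 2 through a closed Zimmerman–Traxler chair on the face opposite the bulky boronate, so the side chain is trans to boron (2S) and the aldol is anti (1S carbinol).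

Step 3
Reactants: 5 (2S,3R)-2-[(1S)-1-hydroxy-3-methylbut-3-en-1-yl]-3-methyl-3-(4,4,5,5-tetramethyl-1,3,2-dioxaborolan-2-yl)cyclopentan-1-one
Product: 6 (1R,2S,3R)-2-[(1S)-1-hydroxy-3-methylbut-3-en-1-yl]-3-methyl-1-(propan-2-yl)-3-(4,4,5,5-tetramethyl-1,3,2-dioxaborolan-2-yl)cyclopentan-1-ol
Conditions: iPrMgCl·LiCl (2.5 equiv), LaCl3·2LiCl (1.1 equiv), THF, −20 to 0 °C; sat. aq. NH4Cl
Reagents that add atoms: isopropylmagnesium chloride, CC(C)[Mg]Cl
Why: Lanthanum-promoted Grignard 1,2-addition (which suppresses enolisation, β-hydride reduction and retro-aldol) to the chelated β-alkoxy ketone occurs on the ring face anti to the adjacent side chain, giving the tertiary alcohol with OH cis to that side chain (1R), while the hindered tertiary pinacol boronate is not attacked by the Grignard reagent.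

Step 4
Reactants: 6 (1R,2S,3R)-2-[(1S)-1-hydroxy-3-methylbut-3-en-1-yl]-3-methyl-1-(propan-2-yl)-3-(4,4,5,5-tetramethyl-1,3,2-dioxaborolan-2-yl)cyclopentan-1-ol
Product: 9 1-[(1S,2S,3R)-3-hydroxy-2-[(1S)-1-hydroxy-3-methylbut-3-en-1-yl]-1-methyl-3-(propan-2-yl)cyclopentyl]prop-2-en-1-one, via lithium boronate complex 7 (not isolated), via methoxyallyl boronic ester 8 (not isolated)
Conditions: methoxyallene (3.4 equiv), n-BuLi (3.3 equiv), THF, −78 °C; add 6, −78 to −40 °C; AcOH (3.5 equiv), −78 °C to rt; then 30 % aq. H2O2, pH 7 phosphate buffer, 0 °C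
Reagents that add atoms: methoxyallene (1-methoxypropa-1,2-diene), COC=C=C; hydrogen peroxide, OO
Why: Proposed new method: two sacrificial equivalents of 1-lithio-1-methoxyallene mask the hydroxyls as lithium alkoxides, a third equivalent (an acryloyl anion equivalent) adds to boron to give ate complex 7, protonation of the central allene carbon by AcOH creates an oxocarbenium-like centre that triggers a 1,2-shift of the tertiary ring carbon from boron to carbon with retention (8), and buffered peroxide oxidation of the α-methoxy allylboronate collapses the hemiketal to the vinyl ketone without epoxidising it, so the former enone β-carbon is joined to an acyl carbon and the quaternary centre is fixed as 1S; the closest known reaction type is the electrophile-induced 1,2-metallate rearrangement of alkenyl and allenyl boronate complexes (Zweifel-type chemistry, including the conversion of boronic esters into enones with lithiated methoxyallene), extended here to a dialkoxide-bearing, neopentyl-like tertiary boronate.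

Step 5
Reactants: 9 1-[(1S,2S,3R)-3-hydroxy-2-[(1S)-1-hydroxy-3-methylbut-3-en-1-yl]-1-methyl-3-(propan-2-yl)cyclopentyl]prop-2-en-1-one
Product: 10 (3R,3aS,4S,8aS)-3,4-dihydroxy-6,8a-dimethyl-3-(propan-2-yl)-2,3,3a,4,5,8a-hexahydroazulen-8(1H)-one
Conditions: second-generation Hoveyda–Grubbs catalyst (7 mol %), toluene (0.005 M), 80 °C
Reagents that add atoms: none
Why: Ring-closing olefin metathesis between the vinyl ketone and the 1,1-disubstituted alkene releases ethene and closes the seven-membered ring as the trisubstituted enone; the trans arrangement of the two side chains gives only the trans-fused hydroazulenone and no stereocentre is touched.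

Step 6
Reactants: 10 (3R,3aS,4S,8aS)-3,4-dihydroxy-6,8a-dimethyl-3-(propan-2-yl)-2,3,3a,4,5,8a-hexahydroazulen-8(1H)-one; 11 3,4,5-trimethoxybenzoyl chloride
Product: 12 (3R,3aS,4S,8aS)-3-hydroxy-6,8a-dimethyl-8-oxo-3-(propan-2-yl)-1,2,3,3a,4,5,8,8a-octahydroazulen-4-yl 3,4,5-trimethoxybenzoate
Conditions: 11 (1.3 equiv), pyridine (3 equiv), DMAP (0.1 equiv), CH2Cl2, 0 °C to rt
Reagents that add atoms: none
Why: DMAP-catalysed acyl transfer is selective for the secondary hydroxyl over the hindered tertiary one, and the weak base at low temperature avoids vinylogous β-elimination of the new ester; no stereocentre is changed.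

**Compound list**
1 | 3-methylbut-3-en-1-ol | CC(=C)CCO | starting material
2 | 3-methylbut-3-enal | CC(=C)CC=O | intermediate
3 | 3-methylcyclopent-2-en-1-one | CC1=CC(=O)CC1 | starting material
4 | 2-{[(3R)-3-methyl-3-(4,4,5,5-tetramethyl-1,3,2-dioxaborolan-2-yl)cyclopent-1-en-1-yl]oxy}-4,4,5,5-tetramethyl-1,3,2-dioxaborolane (boron enolate) | C[C@]1(B2OC(C)(C)C(C)(C)O2)CCC(OB2OC(C)(C)C(C)(C)O2)=C1 | intermediate
5 | (2S,3R)-2-[(1S)-1-hydroxy-3-methylbut-3-en-1-yl]-3-methyl-3-(4,4,5,5-tetramethyl-1,3,2-dioxaborolan-2-yl)cyclopentan-1-one | C=C(C)C[C@H](O)[C@H]1C(=O)CC[C@]1(C)B2OC(C)(C)C(C)(C)O2 | intermediate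
6 | (1R,2S,3R)-2-[(1S)-1-hydroxy-3-methylbut-3-en-1-yl]-3-methyl-1-(propan-2-yl)-3-(4,4,5,5-tetramethyl-1,3,2-dioxaborolan-2-yl)cyclopentan-1-ol | C=C(C)C[C@H](O)[C@H]1[C@](O)(C(C)C)CC[C@]1(C)B2OC(C)(C)C(C)(C)O2 | intermediate
7 | trilithium boronate complex: the boronate of 6 with a 1-methoxypropa-1,2-dien-1-yl group added to tetracoordinate boron and both hydroxyls as lithium alkoxides; ring stereocentres as in 6 | [Li+].[Li+].[Li+].C=C(C)C[C@H]([O-])[C@H]1[C@]([O-])(C(C)C)CC[C@]1(C)[B-]2(OC(C)(C)C(C)(C)O2)C(OC)=C=C | intermediate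
8 | 2-{1-[(1S,2S,3R)-3-hydroxy-2-[(1S)-1-hydroxy-3-methylbut-3-en-1-yl]-1-methyl-3-(propan-2-yl)cyclopentyl]-1-methoxyprop-2-en-1-yl}-4,4,5,5-tetramethyl-1,3,2-dioxaborolane (both epimers at the boron-bearing carbon) | C=C(C)C[C@H](O)[C@H]1[C@](O)(C(C)C)CC[C@]1(C)C(OC)(C=C)B2OC(C)(C)C(C)(C)O2 | intermediate
9 | 1-[(1S,2S,3R)-3-hydroxy-2-[(1S)-1-hydroxy-3-methylbut-3-en-1-yl]-1-methyl-3-(propan-2-yl)cyclopentyl]prop-2-en-1-one | C=C(C)C[C@H](O)[C@H]1[C@](O)(C(C)C)CC[C@]1(C)C(=O)C=C | intermediate
10 | (3R,3aS,4S,8aS)-3,4-dihydroxy-6,8a-dimethyl-3-(propan-2-yl)-2,3,3a,4,5,8a-hexahydroazulen-8(1H)-one | O[C@H]1CC(C)=CC(=O)[C@@]2(C)CC[C@@](O)(C(C)C)[C@H]12 | intermediate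
11 | 3,4,5-trimethoxybenzoyl chloride | COc1cc(C(Cl)=O)cc(OC)c1OC | starting material
12 | (3R,3aS,4S,8aS)-3-hydroxy-6,8a-dimethyl-8-oxo-3-(propan-2-yl)-1,2,3,3a,4,5,8,8a-octahydroazulen-4-yl 3,4,5-trimethoxybenzoate | COc1cc(C(=O)O[C@H]2CC(C)=CC(=O)[C@@]3(C)CC[C@@](O)(C(C)C)[C@H]23)cc(OC)c1OC | target

**Step count**
Total steps: 6. Longest linear sequence: 6 (1 → 2 → 5 → 6 → 9 → 10 → 12).

**Steps most likely to fail**

Step 2 (three-component borylation–aldol). The risks are isomerisation of aldehyde 2 and syn instead of anti aldol selectivity. Fallback: if the trap gives mainly the other carbinol epimer, the route sets out again from 3 (with 2) and accepts it. The epimeric aldol boronate F1 is taken through the same Grignard addition to the epimeric diol boronate F2, the same boronate homologation to the epimeric vinyl ketone F3, and the same ring-closing metathesis to the 4-epi diol enone F4. The ester is then introduced with inversion by a Mitsunobu reaction (3,4,5-trimethoxybenzoic acid, PPh3, DIAD, toluene, 0 °C to rt), which comes back to the route at 12.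

Step 3 (isopropyl addition). The risks are facial selectivity next to the boron-bearing quaternary carbon, retro-aldol, and attack at boron. Fallback: setting out from 5, the secondary hydroxyl is silylated (TESCl, imidazole, DMF) to the triethylsilyl ether ketone F5. Isopropyllithium with CeCl3 (THF, −78 °C) is then added under non-chelating Felkin-type control to give the silyl ether carbinol F6. PPTS in MeOH removes the silyl group, coming back at 6.

Step 4 (boronate homologation). The risks are ate-complex formation at a very hindered tertiary boronate and interference by the two lithium alkoxides. Fallback: setting out from 6, the 1,3-diol is tied up as the acetonide boronate F7 (2,2-dimethoxypropane, PPTS, CH2Cl2), which has no acidic or coordinating oxygen. Lithiated methoxyallene (1.3 equiv), AcOH and buffered H2O2 then give the acetonide vinyl ketone F8. Aqueous AcOH (80 %, rt) releases the diol, coming back at 9.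

**Further compounds**
F1 | step 2 | (2S,3R)-2-[(1R)-1-hydroxy-3-methylbut-3-en-1-yl]-3-methyl-3-(4,4,5,5-tetramethyl-1,3,2-dioxaborolan-2-yl)cyclopentan-1-one | C=C(C)C[C@@H](O)[C@H]1C(=O)CC[C@]1(C)B2OC(C)(C)C(C)(C)O2
F2 | step 2 | (1R,2S,3R)-2-[(1R)-1-hydroxy-3-methylbut-3-en-1-yl]-3-methyl-1-(propan-2-yl)-3-(4,4,5,5-tetramethyl-1,3,2-dioxaborolan-2-yl)cyclopentan-1-ol | C=C(C)C[C@@H](O)[C@H]1[C@](O)(C(C)C)CC[C@]1(C)B2OC(C)(C)C(C)(C)O2
F3 | step 2 | 1-[(1S,2S,3R)-3-hydroxy-2-[(1R)-1-hydroxy-3-methylbut-3-en-1-yl]-1-methyl-3-(propan-2-yl)cyclopentyl]prop-2-en-1-one | C=C(C)C[C@@H](O)[C@H]1[C@](O)(C(C)C)CC[C@]1(C)C(=O)C=C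
F4 | step 2 | (3R,3aS,4R,8aS)-3,4-dihydroxy-6,8a-dimethyl-3-(propan-2-yl)-2,3,3a,4,5,8a-hexahydroazulen-8(1H)-one | O[C@@H]1CC(C)=CC(=O)[C@@]2(C)CC[C@@](O)(C(C)C)[C@H]12
F5 | step 3 | (2S,3R)-3-methyl-2-{(1S)-3-methyl-1-[(triethylsilyl)oxy]but-3-en-1-yl}-3-(4,4,5,5-tetramethyl-1,3,2-dioxaborolan-2-yl)cyclopentan-1-one | C=C(C)C[C@H](O[Si](CC)(CC)CC)[C@H]1C(=O)CC[C@]1(C)B2OC(C)(C)C(C)(C)O2
F6 | step 3 | (1R,2S,3R)-3-methyl-2-{(1S)-3-methyl-1-[(triethylsilyl)oxy]but-3-en-1-yl}-1-(propan-2-yl)-3-(4,4,5,5-tetramethyl-1,3,2-dioxaborolan-2-yl)cyclopentan-1-ol | C=C(C)C[C@H](O[Si](CC)(CC)CC)[C@H]1[C@](O)(C(C)C)CC[C@]1(C)B2OC(C)(C)C(C)(C)O2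
F7 | step 4 | acetonide of diol 6 (2,2-dimethyl-1,3-dioxane bridging the tertiary and secondary carbinol oxygens; stereocentres as in 6) | C=C(C)C[C@@H]1OC(C)(C)O[C@@]2(C(C)C)CC[C@](C)(B3OC(C)(C)C(C)(C)O3)[C@@H]12
F8 | step 4 | the same acetonide of vinyl ketone 9 (stereocentres as in 9) | C=C(C)C[C@@H]1OC(C)(C)O[C@@]2(C(C)C)CC[C@](C)(C(=O)C=C)[C@@H]12
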